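**Plan** (drimane numbering: ring carbons C1–C10, C11 = OCH2 on C9, C12 = CH3 on C8, C13 = OCH2 on C4, C14 = CH3 on C4, C15 = CH3 on C10)
1. Cuts: first the angelate ester at O–C13 and the aryl ether at O–C11. Then, after adding a helper C6=C7 double bond, ring B is cut at C8–C9 and at the fusion bond C5–C10 in one retro-[4+2], which also opens ring A. The open chain is then cut at C4–C5 (1,2-alkenyl shift) and C13–C5 (alkenyl addition).
2. Enabling feature: in ring B the O-bearing C8 sits next to C9, whose substituent C11 can be raised to an ester. C6 and C7 are unsubstituted, and C5 and C10 are spanned by the four-carbon bridge C1–C4 of ring A. This is the pattern of a tethered 1-oxydiene (C5=C6–C7=C8–O) plus enoate (C9=C10–C11).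
3. Forward: methyl geranate supplies C1–C4, C9–C11 and C13–C15, and pent-4-yn-2-ol supplies C5–C8 and C12. The chain is joined at C13 and shifted to C4. Rings A and B form together in step 10, followed by saturation, reduction, etherification, deprotection and acylation.
4. Stereochemistry: C3 and C4 come from the asymmetric epoxidation plus a stereospecific anti 1,2-shift. C5, C8, C9 and C10 come from the alkene geometries, the endo transition state and a dioxane lock. The Z-ester comes from angelic acid.

Key step: step 10

Remark: the carbinol carbons C8 (in 5–11) and C13 (in 8) are epimer mixtures that are erased in steps 8 and 6, so their SMILES carry no descriptor there.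

Step 1
Reactants: 1 methyl geranate
Product: 2 methyl (2E,6E)-8-hydroxy-3,7-dimethylocta-2,6-dienoate
Conditions: SeO2 (0.1 equiv), t-BuOOH (2 equiv), salicylic acid (0.1 equiv), CH2Cl2, rt
Reagents that add atoms: tert-butyl hydroperoxide CC(C)(C)OO
Why: Selenium dioxide-catalysed allylic oxidation (ene reaction, then [2,3]-sigmatropic shift) should attack only the electron-rich trisubstituted alkene, at the methyl group trans to the chain, giving the (E)-allylic alcohol while the deactivated enoate alkene stays untouched.

Step 2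
Reactants: 2 methyl (2E,6E)-8-hydroxy-3,7-dimethylocta-2,6-dienoate
Product: 3 methyl (2E)-5-[(2R,3R)-3-(hydroxymethyl)-3-methyloxiran-2-yl]-3-methylpent-2-enoate
Conditions: Ti(OiPr)4 (0.1 equiv), D-(−)-diethyl tartrate (0.12 equiv), t-BuOOH (2 equiv, decane), 4 Å MS, CH2Cl2, −20 °C
Reagents that add atoms: tert-butyl hydroperoxide CC(C)(C)OO
Why: In this Katsuki–Sharpless asymmetric epoxidation of an (E)-2-methylalk-2-en-1-ol, the D-(−)-tartrate complex delivers oxygen to the face that gives the (R,R)-epoxide, which fixes C3 for good and C4 provisionally, and the enoate has no allylic hydroxyl and is not touched.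

Step 3
Reactants: 3 methyl (2E)-5-[(2R,3R)-3-(hydroxymethyl)-3-methyloxiran-2-yl]-3-methylpent-2-enoate
Product: 4 methyl (2E)-5-[(2R,3S)-3-formyl-3-methyloxiran-2-yl]-3-methylpent-2-enoate
Conditions: TEMPO (0.1 equiv), PhI(OAc)2 (1.1 equiv), CH2Cl2, rt
Reagents that add atoms: none
Why: Oxoammonium (TEMPO) oxidation of a primary alcohol stops at the aldehyde under nearly neutral conditions that spare the epoxide, and C4 is fully substituted and cannot epimerise (the descriptor changes only through the priority rules).

Step 4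
Reactants: 5 pent-4-yn-2-ol (racemic)
Product: 7 (E)-5-iodopent-4-en-2-ol, via alkenylzirconocene 6 (not isolated)
Conditions: Cp2Zr(H)Cl (2.2 equiv), THF, rt; then iodine, 0 °C
Reagents that add atoms: Cp2Zr(H)Cl [H][Zr](Cl)(C1C=CC=C1)C1C=CC=C1 (atoms end in 6 only); iodine [I][I]
Why: In this hydrozirconation–iodinolysis, the first equivalent is consumed by the hydroxyl, the second adds syn with zirconium on the terminal carbon, and C–Zr cleavage by iodine proceeds with retention to give the (E)-iodide.

Step 5
Reactants: 4 methyl (2E)-5-[(2R,3S)-3-formyl-3-methyloxiran-2-yl]-3-methylpent-2-enoate; 7 (E)-5-iodopent-4-en-2-ol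
Product: 8 methyl (2E)-5-{(2R,3R)-3-[(2E)-1,5-dihydroxyhex-2-en-1-yl]-3-methyloxiran-2-yl}-3-methylpent-2-enoate
Conditions: CrCl2 (4 equiv), NiCl2 (1 mol %), DMF, rt
Reagents that add atoms: none
Why: In this Nozaki–Hiyama–Kishi coupling, the alkenylchromium reagent adds only to the aldehyde, tolerates ester, epoxide and free hydroxyl, and keeps the E geometry, and the new carbinol centre C13 need not be controlled because it becomes sp2 in step 6.

Step 6
Reactants: 8 methyl (2E)-5-{(2R,3R)-3-[(2E)-1,5-dihydroxyhex-2-en-1-yl]-3-methyloxiran-2-yl}-3-methylpent-2-enoate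
Product: 10 methyl (2E,6R,7S,8E)-6,11-dihydroxy-7-(hydroxymethyl)-3,7-dimethyldodeca-2,8-dienoate, via hydroxy aldehyde 9 (not isolated)
Conditions: BF3·OEt2 (0.3 equiv), CH2Cl2, −78 °C; aq NaHCO3 work-up; crude, NaBH4, MeOH, 0 °C
Reagents that add atoms: none
Why: In this semipinacol rearrangement of a 2,3-epoxy alcohol, the Lewis acid ionises the tertiary C4–O bond while the alkenyl group (a better migrating group than H) shifts from C13 to C4 anti to the leaving oxygen, so C4 is inverted stereospecifically into the quaternary centre with C3–O untouched, and the retro-aldol-prone aldehyde is reduced at once without harm to the enoate.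

Step 7
Reactants: 10 methyl (2E,6R,7S,8E)-6,11-dihydroxy-7-(hydroxymethyl)-3,7-dimethyldodeca-2,8-dienoate
Product: 11 methyl (2E)-5-{(4R,5S)-5-[(1E)-4-hydroxypent-1-en-1-yl]-2,2,5-trimethyl-1,3-dioxan-4-yl}-3-methylpent-2-enoate
Conditions: 2,2-dimethoxypropane (5 equiv), PPTS (cat.), CH2Cl2, rt
Reagents that add atoms: 2,2-dimethoxypropane COC(C)(C)OC
Why: Acid-catalysed transketalisation gives the six-membered acetonide of the O3/O13 1,3-diol under thermodynamic control, and the remote C8 hydroxyl cannot form a ring and stays free.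

Step 8
Reactants: 11 methyl (2E)-5-{(4R,5S)-5-[(1E)-4-hydroxypent-1-en-1-yl]-2,2,5-trimethyl-1,3-dioxan-4-yl}-3-methylpent-2-enoate
Product: 12 methyl (2E)-3-methyl-5-{(4R,5S)-2,2,5-trimethyl-5-[(1E)-4-oxopent-1-en-1-yl]-1,3-dioxan-4-yl}pent-2-enoate
Conditions: Dess–Martin periodinane (1.3 equiv), pyridine (3 equiv), CH2Cl2, 0 °C
Reagents that add atoms: none
Why: Buffered Dess–Martin oxidation converts the homoallylic alcohol into the β,γ-unsaturated methyl ketone without acid or base strong enough to move the alkene into conjugation.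

Step 9
Reactants: 12 methyl (2E)-3-methyl-5-{(4R,5S)-2,2,5-trimethyl-5-[(1E)-4-oxopent-1-en-1-yl]-1,3-dioxan-4-yl}pent-2-enoate
Product: 13 methyl (2E)-3-methyl-5-{(4R,5S)-2,2,5-trimethyl-5-[(1E,3Z)-4-(triethylsilyloxy)penta-1,3-dien-1-yl]-1,3-dioxan-4-yl}pent-2-enoate
Conditions: Et3SiOTf (1.3 equiv), Et3N (2.5 equiv), CH2Cl2, −78 to 0 °C
Reagents that add atoms: triethylsilyl triflate CC[Si](CC)(CC)OS(=O)(=O)C(F)(F)F
Why: In this soft enolisation, the O-silylated ketone should lose the doubly activated (allylic and α-keto) C7–H rather than a C12–H, giving the through-conjugated dienol ether, strain between C12 and C6 favours the usual (Z)-enol silane with O8 cis to C6, and enoate and acetonide are inert at this temperature.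

Step 10
Reactants: 13 methyl (2E)-3-methyl-5-{(4R,5S)-2,2,5-trimethyl-5-[(1E,3Z)-4-(triethylsilyloxy)penta-1,3-dien-1-yl]-1,3-dioxan-4-yl}pent-2-enoate
Product: 14 methyl (3R,4S,5S,8S,9S,10R)-3,13-(isopropylidenedioxy)-8-(triethylsilyloxy)drim-6-en-11-oate
Conditions: toluene (0.01 M), BHT (cat.), 180 °C, sealed tube
Reagents that add atoms: none
Why: The step is a concerted, asynchronous intramolecular [4+2] cycloaddition of the electron-rich (5E,7Z)-1-silyloxy-1-methyl diene C5=C6–C7=C8 onto the (E)-enoate C9=C10, and its closest known type is the thermal intramolecular Diels–Alder reaction of terminally activated 1,7,9-decatrienes and of 1-silyloxydienes. Ring A closes through C5–C10 with the bridge C1–C4 in a chair, and ring B closes as a boat-like cyclohexene through C5–C10 and C8–C9 (fused mode, both new rings six-membered). C9 and C10 follow from suprafacial addition to the (E)-enoate (C11 cis to C15), C5 and C8 follow from the diene geometry (C4 and C12 outside, H5 and O8 inside, so O8 ends trans to C11 and C12 axial), and the trans ring fusion follows from the transition state with the ester endo and the bridge exo. The absolute sense comes from C3 and C4, because only the dioxane chair with C2 and C5 both equatorial lets C5 reach C10, which fixes the ring A chair with O3 and C13 equatorial and C14 axial and places C6 equatorial on C5. Regiochemistry is imposed by the bridge and is matched electronically, since the largest HOMO coefficient at C5 meets the β-carbon C10 and the O-bearing C8 meets the α-carbon C9, and no other π bond is present. The selectivity needed is endo over exo, which rests on overlap of the ester with C6–C7 and on the fact that both transition states carry one axial carbon on C10 syn to C14, so sterics do not favour the cis-decalin.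

Step 11
Reactants: 14 methyl (3R,4S,5S,8S,9S,10R)-3,13-(isopropylidenedioxy)-8-(triethylsilyloxy)drim-6-en-11-oate
Product: 15 methyl (3R,4S,5S,8S,9S,10R)-3,13-(isopropylidenedioxy)-8-(triethylsilyloxy)driman-11-oate
Conditions: H2 (1 atm), PtO2, EtOAc, rt
Reagents that add atoms: none
Why: Heterogeneous hydrogenation removes the helper alkene C6=C7, which is the only C=C left, forms no stereocentre, and in an aprotic solvent leaves the silyl ether and acetonide intact.

Step 12
Reactants: 15 methyl (3R,4S,5S,8S,9S,10R)-3,13-(isopropylidenedioxy)-8-(triethylsilyloxy)driman-11-oate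
Product: 16 (3R,4S,5S,8S,9R,10R)-3,13-(isopropylidenedioxy)-8-(triethylsilyloxy)driman-11-ol
Conditions: LiAlH4 (2 equiv), Et2O, 0 °C to rt
Reagents that add atoms: none
Why: Hydride reduction of the equatorial ester gives the primary alcohol C11–OH, acetonide and silyl ether are inert, and C9 is not touched (its descriptor changes only through the priority rules).

Step 13
Reactants: 16 (3R,4S,5S,8S,9R,10R)-3,13-(isopropylidenedioxy)-8-(triethylsilyloxy)driman-11-ol; 17 umbelliferone (7-hydroxycoumarin)
Product: 18 7-{[(3R,4S,5S,8S,9R,10R)-3,13-(isopropylidenedioxy)-8-(triethylsilyloxy)driman-11-yl]oxy}coumarin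
Conditions: PPh3 (2 equiv), DIAD (2 equiv), THF, 0 to 50 °C
Reagents that add atoms: none
Why: In this Mitsunobu etherification, the acidic phenol displaces the oxyphosphonium group at the only free, primary carbinol C11 by an SN2 process under neutral conditions that spare the lactone, and no stereocentre is involved.

Step 14
Reactants: 18 7-{[(3R,4S,5S,8S,9R,10R)-3,13-(isopropylidenedioxy)-8-(triethylsilyloxy)driman-11-yl]oxy}coumarin
Product: 19 7-{[(3R,4S,5S,8S,9R,10R)-3,8,13-trihydroxydriman-11-yl]oxy}coumarin
Conditions: HCl (1 M aq)/THF 1:4, rt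
Reagents that add atoms: none
Why: Mild acid hydrolysis cleaves the acetonide and the triethylsilyl ether in one operation, while aryl ether, coumarin and the non-allylic tertiary alcohol survive dilute acid at room temperature.

Step 15
Reactants: 19 7-{[(3R,4S,5S,8S,9R,10R)-3,8,13-trihydroxydriman-11-yl]oxy}coumarin; 20 angelic acid, (Z)-2-methylbut-2-enoic acid
Product: 22 target CNP0139045.1 (13-O-angelate of 19), via angelic 2,4,6-trichlorobenzoic anhydride 21 (not isolated)
Conditions: 20 (1.2 equiv), 2,4,6-trichlorobenzoyl chloride (1.2 equiv), Et3N (1.3 equiv), toluene, rt; then 19, toluene, 80 °C, no DMAP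
Reagents that add atoms: 2,4,6-trichlorobenzoyl chloride O=C(Cl)c1c(Cl)cc(Cl)cc1Cl (atoms end in 21 only)
Why: In this Yamaguchi-type mixed-anhydride esterification without a nucleophilic catalyst the Z geometry of the angelate is kept, and the primary C13–OH should react ahead of the secondary C3–OH, which is flanked by quaternary C4, and the inert tertiary C8–OH.

**Compound list**
1 | methyl geranate, methyl (2E)-3,7-dimethylocta-2,6-dienoate | COC(=O)/C=C(\C)CCC=C(C)C | starting material
2 | methyl (2E,6E)-8-hydroxy-3,7-dimethylocta-2,6-dienoate | COC(=O)/C=C(\C)CC/C=C(\C)CO | intermediate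
3 | methyl (2E)-5-[(2R,3R)-3-(hydroxymethyl)-3-methyloxiran-2-yl]-3-methylpent-2-enoate | COC(=O)/C=C(\C)CC[C@H]1O[C@]1(C)CO | intermediate
4 | methyl (2E)-5-[(2R,3S)-3-formyl-3-methyloxiran-2-yl]-3-methylpent-2-enoate | COC(=O)/C=C(\C)CC[C@H]1O[C@]1(C)C=O | intermediate
5 | pent-4-yn-2-ol (racemic) | CC(O)CC#C | starting material
6 | (E)-alkenylzirconocene chloride of the zirconium alkoxide of 5 (not isolated) | CC(C/C=C/[Zr](Cl)(C1C=CC=C1)C1C=CC=C1)O[Zr](Cl)(C1C=CC=C1)C1C=CC=C1 | intermediate
7 | (E)-5-iodopent-4-en-2-ol | CC(O)C/C=C/I | intermediate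
8 | methyl (2E)-5-{(2R,3R)-3-[(2E)-1,5-dihydroxyhex-2-en-1-yl]-3-methyloxiran-2-yl}-3-methylpent-2-enoate | COC(=O)/C=C(\C)CC[C@H]1O[C@]1(C)C(O)/C=C/CC(C)O | intermediate
9 | methyl (2E,6R,7R,8E)-7-formyl-6,11-dihydroxy-3,7-dimethyldodeca-2,8-dienoate (not isolated) | COC(=O)/C=C(\C)CC[C@@H](O)[C@](C)(C=O)/C=C/CC(C)O | intermediate
10 | methyl (2E,6R,7S,8E)-6,11-dihydroxy-7-(hydroxymethyl)-3,7-dimethyldodeca-2,8-dienoate | COC(=O)/C=C(\C)CC[C@@H](O)[C@](C)(CO)/C=C/CC(C)O | intermediate
11 | acetonide alcohol, (4R,5S)-1,3-dioxane with (1E)-4-hydroxypent-1-enyl on C5 of the dioxane | COC(=O)/C=C(\C)CC[C@H]1OC(C)(C)OC[C@]1(C)/C=C/CC(C)O | intermediate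
12 | acetonide β,γ-unsaturated methyl ketone | COC(=O)/C=C(\C)CC[C@H]1OC(C)(C)OC[C@]1(C)/C=C/CC(C)=O | intermediate
13 | (1E,3Z)-triethylsilyl dienol ether of 12 | COC(=O)/C=C(\C)CC[C@H]1OC(C)(C)OC[C@]1(C)/C=C/C=C(/C)O[Si](CC)(CC)CC | intermediate
14 | methyl (3R,4S,5S,8S,9S,10R)-3,13-(isopropylidenedioxy)-8-(triethylsilyloxy)drim-6-en-11-oate | CC1(C)OC[C@]2(C)[C@H]3C=C[C@](C)(O[Si](CC)(CC)CC)[C@@H](C(=O)OC)[C@]3(C)CC[C@H]2O1 | intermediate
15 | methyl (3R,4S,5S,8S,9S,10R)-3,13-(isopropylidenedioxy)-8-(triethylsilyloxy)driman-11-oate | CC1(C)OC[C@]2(C)[C@H]3CC[C@](C)(O[Si](CC)(CC)CC)[C@@H](C(=O)OC)[C@]3(C)CC[C@H]2O1 | intermediate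
16 | (3R,4S,5S,8S,9R,10R)-3,13-(isopropylidenedioxy)-8-(triethylsilyloxy)driman-11-ol | CC1(C)OC[C@]2(C)[C@H]3CC[C@](C)(O[Si](CC)(CC)CC)[C@@H](CO)[C@]3(C)CC[C@H]2O1 | intermediate
17 | umbelliferone (7-hydroxycoumarin) | Oc1ccc2ccc(=O)oc2c1 | starting material
18 | 7-O-(protected driman-11-yl)coumarin | CC1(C)OC[C@]2(C)[C@H]3CC[C@](C)(O[Si](CC)(CC)CC)[C@@H](COc4ccc5ccc(=O)oc5c4)[C@]3(C)CC[C@H]2O1 | intermediate
19 | 7-{[(3R,4S,5S,8S,9R,10R)-3,8,13-trihydroxydriman-11-yl]oxy}coumarin | OC[C@]1(C)[C@H]2CC[C@](C)(O)[C@@H](COc3ccc4ccc(=O)oc4c3)[C@]2(C)CC[C@H]1O | intermediate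
20 | angelic acid, (Z)-2-methylbut-2-enoic acid | C/C=C(/C)C(=O)O | starting material
21 | angelic 2,4,6-trichlorobenzoic anhydride (not isolated) | C/C=C(/C)C(=O)OC(=O)c1c(Cl)cc(Cl)cc1Cl | intermediate
22 | CNP0139045.1, (3R,4S,5S,8S,9R,10R)-13-angeloyloxy-3,8-dihydroxydriman-11-yl umbelliferyl ether | C/C=C(/C)C(=O)OC[C@]1(C)[C@H]2CC[C@](C)(O)[C@@H](COc3ccc4ccc(=O)oc4c3)[C@]2(C)CC[C@H]1O | target

Total steps: 15. Longest linear sequence: 14 (steps 1–3 and 5–15).

**Steps most likely to fail**

Step 10. The cycloaddition may be too slow, because both new bonds end at or next to fully substituted carbons. The dienol ether could then decay on long heating, or endo selectivity could erode. The fallback changes the activating group of the dienophile and therefore the later route. It sets out from 13. DIBAL-H (CH2Cl2, −78 °C) reduces the enoate to the allylic alcohol F1, and MnO2 (CH2Cl2, rt) gives the enal F2. The far more reactive F2 should cyclise in toluene at 80–110 °C, or with Me2AlCl at −78 °C with a stronger endo preference, to the aldehyde cycloadduct F3. NaBH4 (MeOH, 0 °C) gives the unsaturated alcohol F4, and H2/PtO2 (EtOAc) comes back to the route at 16.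

Step 9. Enolisation may go toward the methyl group, Z geometry may be lost, or the alkene may drift into conjugation. The fallback avoids an isolated dienol ether and uses the anion itself as the four-carbon partner. It sets out from 12. KHMDS (1.05 equiv, THF, −78 to 0 °C) removes the most acidic C7–H. The extended potassium dienolate can reach C10 only through C5 (six-membered ring), and the ester enolate so formed closes onto C8. This is a charge-accelerated formal [4+2], that is a vinylogous Michael addition followed by an aldol addition. Protonation gives the hydroxy ester cycloadduct F5, and Et3SiOTf/2,6-lutidine (CH2Cl2, 0 °C) comes back at 14.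

Step 13. Displacement at the hindered C11 may be sluggish, allowing alkylation of the hydrazide or silyl migration from O8 to O11 to compete. The fallback reverses the roles so that the alcohol is the nucleophile and the arene the electrophile. It sets out from 16, which is coupled with commercial 7-bromocoumarin by palladium-catalysed C–O cross-coupling (Pd2(dba)3, t-BuBrettPhos, Cs2CO3, toluene, 90 °C). It comes back at 18 without any new isolated compound.

**Further compounds**
F1 | step 10 | allylic alcohol from reduction of the enoate of 13 | OC/C=C(\C)CC[C@H]1OC(C)(C)OC[C@]1(C)/C=C/C=C(/C)O[Si](CC)(CC)CC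
F2 | step 10 | (E)-enal analogue of 13 | O=C/C=C(\C)CC[C@H]1OC(C)(C)OC[C@]1(C)/C=C/C=C(/C)O[Si](CC)(CC)CC
F3 | step 10 | 3,13-(isopropylidenedioxy)-8-(triethylsilyloxy)drim-6-en-11-al | CC1(C)OC[C@]2(C)[C@H]3C=C[C@](C)(O[Si](CC)(CC)CC)[C@@H](C=O)[C@]3(C)CC[C@H]2O1
F4 | step 10 | 3,13-(isopropylidenedioxy)-8-(triethylsilyloxy)drim-6-en-11-ol | CC1(C)OC[C@]2(C)[C@H]3C=C[C@](C)(O[Si](CC)(CC)CC)[C@@H](CO)[C@]3(C)CC[C@H]2O1
F5 | step 9 | methyl 8-hydroxy-3,13-(isopropylidenedioxy)drim-6-en-11-oate | CC1(C)OC[C@]2(C)[C@H]3C=C[C@](C)(O)[C@@H](C(=O)OC)[C@]3(C)CC[C@H]2O1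
F0 | step 13 | none | none
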